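**Plan**

Target: (2S)-5,7-dimethoxy-2-(4-methoxyphenyl)-6-(3-methylbut-2-enyl)chromane (flavan numbering; ring A = benzo ring, ring B = 4-methoxyphenyl, ring C = pyran).
Retrosynthesis cuts, in this order: C2–H (hydride onto a 2,3-enol ether), C2=C3 (ring C), the O1–C2 ester bond, C4a–C4 (Claisen) and the C6–CH2 prenyl bond.
Enabling feature: O1–C2, with ring A on O1 and ring B on C2, is the skeleton of an aryl 4-methoxybenzoate, and C4–C3 on C4a is an ortho-allyl group, so ring C lacks only the C2–C3 bond.
Forward: ring A is bought as 3,5-dimethoxyphenol and receives the prenyl group (C6) by lithiation between the methoxy groups, then the allyl group (C4a) by O-allylation and Claisen rearrangement. Ring B enters by acylation, and ring C closes last by titanium-mediated carbonyl–olefin metathesis to the 4H-chromene.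
Stereochemistry: the only stereocentre, C2 (S), is set in the last step by catalyst-controlled hydride transfer to the flavan-2-ylium ion formed from the achiral enol ether.

Key step: step 7

Assumption: the (R)-configured acid of step 8 is taken to give the 2S product; the sense of induction of this ion-pair reduction must be confirmed, and the (S)-acid is used instead if it proves opposite.

**Route**

Step 1
Reactants: 1 3,5-dimethoxyphenol
Product: 2 (3,5-dimethoxyphenoxy)tri(propan-2-yl)silane
Conditions: i-Pr3SiCl, imidazole, DMF, rt
Reagents that add atoms: chlorotri(propan-2-yl)silane, CC(C)[Si](Cl)(C(C)C)C(C)C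
Why: Imidazole-promoted silylation of a phenol (silyl ether protection) is routine, and the bulky triisopropylsilyl group masks the acidic OH and shields its two ortho positions from the base used next.

Step 2
Reactants: 2 (3,5-dimethoxyphenoxy)tri(propan-2-yl)silane; 3 prenyl bromide (1-bromo-3-methylbut-2-ene)
Product: 5 [3,5-dimethoxy-4-(3-methylbut-2-enyl)phenoxy]tri(propan-2-yl)silane, via aryllithium 4 (not isolated)
Conditions: n-BuLi, THF, 0 °C to rt; then CuBr·SMe2, 3, −78 °C to rt
Reagents that add atoms: prenyl bromide (3), CC(C)=CCBr
Why: Directed ortho-metalation should occur at the carbon flanked by the two methoxy groups, which cooperate in binding lithium while the hindered silyloxy group does not direct, and copper-mediated allylic substitution of prenyl bromide then gives the linear (SN2) prenyl arene.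

Step 3
Reactants: 5 [3,5-dimethoxy-4-(3-methylbut-2-enyl)phenoxy]tri(propan-2-yl)silane
Product: 6 3,5-dimethoxy-4-(3-methylbut-2-enyl)phenol
Conditions: Bu4NF (1 M in wet THF), THF, 0 °C
Reagents that add atoms: none
Why: Fluoride-driven cleavage of the Si–O bond (desilylation) should free the phenol without touching the methyl ethers or the prenyl alkene.

Step 4
Reactants: 6 3,5-dimethoxy-4-(3-methylbut-2-enyl)phenol; 7 allyl bromide
Product: 8 1,3-dimethoxy-2-(3-methylbut-2-enyl)-5-(prop-2-enyloxy)benzene
Conditions: K2CO3, acetone, reflux
Reagents that add atoms: allyl bromide (7), C=CCBr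
Why: Williamson ether synthesis of a phenoxide with an unhindered allylic bromide under weak-base conditions should give clean O-allylation.

Step 5
Reactants: 8 1,3-dimethoxy-2-(3-methylbut-2-enyl)-5-(prop-2-enyloxy)benzene
Product: 10 2-allyl-3,5-dimethoxy-4-(3-methylbut-2-enyl)phenol, via 6-allylcyclohexa-2,4-dienone 9 (not isolated)
Conditions: PhNEt2, 190 °C, sealed tube, N2
Reagents that add atoms: none
Why: The aromatic Claisen rearrangement, a [3,3]-sigmatropic shift to the ortho dienone followed by tautomerisation, places the allyl group on an ortho carbon, and since the two ortho positions are related by the mirror plane of the ring only one isomer can form; the amine solvent suppresses acid-induced cyclisation of the ortho-allylphenol.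

Step 6
Reactants: 10 2-allyl-3,5-dimethoxy-4-(3-methylbut-2-enyl)phenol; 11 4-methoxybenzoyl chloride
Product: 12 2-allyl-3,5-dimethoxy-4-(3-methylbut-2-enyl)phenyl 4-methoxybenzoate
Conditions: Et3N, DMAP (cat.), CH2Cl2, 0 °C to rt
Reagents that add atoms: 4-methoxybenzoyl chloride (11), COc1ccc(C(=O)Cl)cc1
Why: DMAP-catalysed acylation of the phenol by the acid chloride (nucleophilic catalysis through the acylpyridinium) should form the O1–C2 ester bond under non-acidic conditions that leave both alkenes untouched.

Step 7
Reactants: 12 2-allyl-3,5-dimethoxy-4-(3-methylbut-2-enyl)phenyl 4-methoxybenzoate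
Product: 14 5,7-dimethoxy-2-(4-methoxyphenyl)-6-(3-methylbut-2-enyl)-4H-chromene, via aryl 1-arylvinyl ether 13 (not isolated)
Conditions: Cp2Ti(μ-CH2)(μ-Cl)AlMe2 (Tebbe reagent, 4 equiv), pyridine (cat.), THF/toluene, −40 °C to rt, then 65 °C; aq. NaOH quench, basic Al2O3
Reagents that add atoms: none
Why: The titanocene methylidene released from the Tebbe reagent adds across the ester carbonyl to an oxatitanacyclobutane that collapses to vinyl ether 13 and titanocene oxide, a Tebbe methylenation for which aryl benzoates are standard substrates. On heating, a further methylidene adds to the monosubstituted allyl alkene, the titanacyclobutane opens with loss of ethylene to a titanium alkylidene at C3, and this adds intramolecularly to the 1,1-disubstituted enol ether; cycloreversion forms C2=C3 and returns the methylidene. The closest known reaction type is the olefinic ester cyclisation to six-membered cyclic enol ethers with excess Tebbe reagent, together with the two-stage methylenation and ring-closing metathesis route to 4H-chromenes. Ring C closes as a six-membered ring by ring-closing metathesis between C2 and C3 through a bicyclic titanacyclobutane. No stereocentre is formed. The step needs the carbonyl to be methylenated first and the alkylidene to form only at the allyl group: the ester reacts at low temperature before any alkene does, the trisubstituted prenyl alkene is too hindered to form a titanacyclobutane, and the basic quench protects the acid-labile enol ether.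

Step 8
Reactants: 14 5,7-dimethoxy-2-(4-methoxyphenyl)-6-(3-methylbut-2-enyl)-4H-chromene
Product: 16 (2S)-5,7-dimethoxy-2-(4-methoxyphenyl)-6-(3-methylbut-2-enyl)chromane, via flavan-2-ylium ion pair 15 (not isolated)
Conditions: (R)-3,3′-bis(2,4,6-triisopropylphenyl)-1,1′-binaphthalene-2,2′-diyl N-(trifluoromethanesulfonyl)phosphoramide (5–10 mol %), diethyl 2,6-dimethyl-1,4-dihydropyridine-3,5-dicarboxylate (Hantzsch ester, 1.5 equiv), 5 Å molecular sieves, toluene, 0 °C to rt
Reagents that add atoms: none
Why: Proposed new method: the strong chiral acid should protonate the enol ether at C3 to give the 4-methoxyphenyl-stabilised flavan-2-ylium ion as a contact ion pair with the chiral phosphoramidate, and the Hantzsch ester then transfers hydride to C2 on the face left open by the 3,3′-aryl groups, so that C2 is set as S under catalyst control and the acid is returned by the pyridinium; the closest known reaction types are chiral phosphoric acid/Hantzsch ester transfer hydrogenations of enamides and cyclic imines and chiral-anion-controlled additions to oxocarbenium ions, and the weakly basic prenyl alkene should be neither protonated nor reduced.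

**Compound list**

1 | 3,5-dimethoxyphenol | COc1cc(O)cc(OC)c1 | starting material
2 | (3,5-dimethoxyphenoxy)tri(propan-2-yl)silane | COc1cc(O[Si](C(C)C)(C(C)C)C(C)C)cc(OC)c1 | intermediate
3 | prenyl bromide (1-bromo-3-methylbut-2-ene) | CC(C)=CCBr | starting material
4 | [2,6-dimethoxy-4-(triisopropylsilyloxy)phenyl]lithium | [Li]c1c(OC)cc(O[Si](C(C)C)(C(C)C)C(C)C)cc1OC | intermediate (not isolated)
5 | [3,5-dimethoxy-4-(3-methylbut-2-enyl)phenoxy]tri(propan-2-yl)silane | COc1cc(O[Si](C(C)C)(C(C)C)C(C)C)cc(OC)c1CC=C(C)C | intermediate
6 | 3,5-dimethoxy-4-(3-methylbut-2-enyl)phenol | COc1cc(O)cc(OC)c1CC=C(C)C | intermediate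
7 | allyl bromide | C=CCBr | starting material
8 | 1,3-dimethoxy-2-(3-methylbut-2-enyl)-5-(prop-2-enyloxy)benzene | C=CCOc1cc(OC)c(CC=C(C)C)c(OC)c1 | intermediate
9 | 6-allyl-3,5-dimethoxy-4-(3-methylbut-2-enyl)cyclohexa-2,4-dien-1-one (racemic) | C=CCC1C(=O)C=C(OC)C(CC=C(C)C)=C1OC | intermediate (not isolated)
10 | 2-allyl-3,5-dimethoxy-4-(3-methylbut-2-enyl)phenol | C=CCc1c(O)cc(OC)c(CC=C(C)C)c1OC | intermediate
11 | 4-methoxybenzoyl chloride | COc1ccc(C(=O)Cl)cc1 | starting material
12 | 2-allyl-3,5-dimethoxy-4-(3-methylbut-2-enyl)phenyl 4-methoxybenzoate | COc1ccc(cc1)C(=O)Oc1cc(OC)c(CC=C(C)C)c(OC)c1CC=C | intermediate (key-step precursor)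
13 | 2-allyl-3,5-dimethoxy-1-[1-(4-methoxyphenyl)ethenyloxy]-4-(3-methylbut-2-enyl)benzene | COc1ccc(cc1)C(=C)Oc1cc(OC)c(CC=C(C)C)c(OC)c1CC=C | intermediate (not isolated)
14 | 5,7-dimethoxy-2-(4-methoxyphenyl)-6-(3-methylbut-2-enyl)-4H-chromene | COc1ccc(cc1)C1=CCc2c(OC)c(CC=C(C)C)c(OC)cc2O1 | intermediate (key-step product)
15 | 5,7-dimethoxy-2-(4-methoxyphenyl)-6-(3-methylbut-2-enyl)-3,4-dihydrochromenylium cation, paired with the chiral phosphoramidate anion | COc1ccc(cc1)C1=[O+]c2cc(OC)c(CC=C(C)C)c(OC)c2CC1 | intermediate (not isolated)
16 | (2S)-5,7-dimethoxy-2-(4-methoxyphenyl)-6-(3-methylbut-2-enyl)chromane | COc1ccc([C@@H]2CCc3c(cc(OC)c(CC=C(C)C)c3OC)O2)cc1 | target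

**Count**

Total steps: 8. Longest linear sequence: 8 steps (1 to 16).

**Steps most likely to fail**

1. Step 8 (proposed method). The ion pair has no hydrogen-bond anchor, so facial discrimination in the hydride transfer may be poor; adventitious water may also open the oxocarbenium ion hydrolytically. The fallback uses known chemistry; it sets out from chromene 14 and comes back at target 16. Dilute HCl in THF/water at rt hydrolyses the enol ether to 3-[6-hydroxy-2,4-dimethoxy-3-(3-methylbut-2-enyl)phenyl]-1-(4-methoxyphenyl)propan-1-one F1. Noyori asymmetric transfer hydrogenation with RuCl(p-cymene)[(R,R)-TsDPEN] in HCO2H/Et3N should reduce the aryl ketone to (1R)-3-[6-hydroxy-2,4-dimethoxy-3-(3-methylbut-2-enyl)phenyl]-1-(4-methoxyphenyl)propan-1-ol F2 without touching the prenyl alkene. An intramolecular Mitsunobu etherification (PPh3, DIAD, THF, 0 °C) then re-forms the O1–C2 bond with inversion to give (2S)-16. The C2–C3 bond made in step 7 is kept; only the ring is opened and re-closed.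

2. Step 7. The sequence may stall after carbonyl methylenation because the titanium alkylidene fails to engage the hindered 1-aryl enol ether, or the vinyl ether may hydrolyse during handling. The fallback sets out from ester 12 and comes back at chromene 14. Methylenation alone (Tebbe reagent, 1.2 equiv, −40 to 0 °C, basic quench) gives vinyl ether 13, which is isolated on basic Al2O3. Catalytic ring-closing metathesis with the Schrock alkylidene Mo(=CHCMe2Ph)(=N-2,6-i-Pr2C6H3)[OCMe(CF3)2]2 in benzene at 25–60 °C then closes ring C. This replaces the stoichiometric titanium ring closure by a catalytic molybdenum one and avoids the allyl-to-propenyl isomerisation that ruthenium hydrides can cause. No new compound is made.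

3. Step 2. Metalation may take place next to the silyl ether with silyl migration to carbon, or the allylic coupling may proceed with transposition to the 1,1-dimethylallyl isomer. The fallback sets out from prenyl bromide 3 and comes back at phenol 6, bypassing steps 1 to 3. Commercial 1,3-dimethoxybenzene F3 is lithiated at its only doubly activated position (n-BuLi, THF, 0 °C to rt) to (2,6-dimethoxyphenyl)lithium F4. This is coupled with 3 in the presence of CuBr·SMe2 to give 1,3-dimethoxy-2-(3-methylbut-2-enyl)benzene F5. Sterically controlled C–H borylation ([Ir(OMe)(cod)]2, 4,4′-di-tert-butyl-2,2′-bipyridine, B2pin2, THF, 80 °C) at the one position not flanked by a substituent gives 2-[3,5-dimethoxy-4-(3-methylbut-2-enyl)phenyl]-4,4,5,5-tetramethyl-1,3,2-dioxaborolane F6. Oxidation with NaBO3·4H2O in THF/water, which spares the prenyl alkene, gives phenol 6.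

**Further compounds**

F1 | step 8 | 3-[6-hydroxy-2,4-dimethoxy-3-(3-methylbut-2-enyl)phenyl]-1-(4-methoxyphenyl)propan-1-one | COc1ccc(cc1)C(=O)CCc1c(O)cc(OC)c(CC=C(C)C)c1OC
F2 | step 8 | (1R)-3-[6-hydroxy-2,4-dimethoxy-3-(3-methylbut-2-enyl)phenyl]-1-(4-methoxyphenyl)propan-1-ol | COc1ccc([C@H](O)CCc2c(O)cc(OC)c(CC=C(C)C)c2OC)cc1
F0 | step 7 | none | none
F3 | step 2 | 1,3-dimethoxybenzene (commercial) | COc1cccc(OC)c1
F4 | step 2 | (2,6-dimethoxyphenyl)lithium | [Li]c1c(OC)cccc1OC
F5 | step 2 | 1,3-dimethoxy-2-(3-methylbut-2-enyl)benzene | COc1cccc(OC)c1CC=C(C)C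
F6 | step 2 | 2-[3,5-dimethoxy-4-(3-methylbut-2-enyl)phenyl]-4,4,5,5-tetramethyl-1,3,2-dioxaborolane | COc1cc(B2OC(C)(C)C(C)(C)O2)cc(OC)c1CC=C(C)C
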